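**Plan**

- Core numbering: 2-oxabicyclo[4.2.0]oct-4-en-3-one with C1 (quaternary, phenethyl), O2, C3 (lactone C=O), C4, C5 (C–OMe), C6 (fusion CH), C7 (CHPh), C8 (CH–pyranonyl).
- Cuts, in retrosynthetic order: C8–C6' to the 4-methoxy-2-pyranone; C1–CH2 (phenethyl) together with O2–C3 (lactone); C1–C6 and C7–C8 (ketene [2+2]); C4–C5 (acetate aldol).
- Enabling feature: on the cyclobutane ring (C1, C6, C7, C8), O2 at C1 is cis to the C5–C4–C3 chain on C6 and to the phenyl on C7. A carbon nucleophile entering a C1 ketone from the face these two cis groups leave open therefore puts the alkoxide on their side, and the six-membered lactone ring (O2, C3, C4, C5, C6, C1) closes onto the ester carbon C3.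
- Forward order: aldol chain, Z-alkene, cyclobutanone by dichloroketene [2+2], lactone ring in the organocerium step, C5 oxidation and O-methylation, removal of one chlorine at C8, pyranone joined last (convergent with a two-step chloropyranone).
- Stereochemistry: the C5 carbinol (catalytic asymmetric aldol) steers the ketene to one face of the Z-alkene (C6 and C7 cis) and is later erased by oxidation; C1 follows from attack anti to the C6 and C7 substituents; C8 from capture of the C8 radical on the exo face, anti to the C7 phenyl.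

Key step: step 7

Assumption: the ligand antipode used in the aldol step is the one shown by Mosher ester analysis of the aldol product to give the 3R carbinol, and dichloroketene is taken to attack the Z-alkene anti to the allylic silyloxy group in the conformer whose allylic C–H eclipses the double bond; the opposite sense is covered by the fallback for step 5.

**Route**

Step 1
Reactants: 1 methyl acetate
Product: 2 1-methoxy-1-(trimethylsilyloxy)ethene
Conditions: LDA, THF, −78 °C; Me3SiCl, −78 °C → rt; distillation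
Reagents that add atoms: chlorotrimethylsilane, C[Si](C)(C)Cl
Why: Kinetic deprotonation gives the lithium ester enolate, which is O-silylated to the silyl ketene acetal (ester enolate silylation), and distillation removes any C-silylated ester.

Step 2
Reactants: 3 3-phenylprop-2-ynal; 2 1-methoxy-1-(trimethylsilyloxy)ethene
Product: 5 methyl (3R)-3-hydroxy-5-phenylpent-4-ynoate, via O-trimethylsilyl aldol adduct 4 (not isolated)
Conditions: Ti(OiPr)4 (2 mol %), 2'-[(3-bromo-5-tert-butyl-2-hydroxybenzylidene)amino]-1,1'-binaphthalen-2-ol (antipode directing Re-face addition), 3,5-di-tert-butylsalicylic acid, Et2O, −10 °C; then 1 M HCl, THF, 0 °C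
Reagents that add atoms: none
Why: Catalytic enantioselective Mukaiyama acetate aldol addition of a silyl ketene acetal to a conjugated ynal at a chiral titanium Lewis acid, a substrate class on which this catalyst type is established; Re-face addition sets the 3R carbinol and dilute acid cleaves the O-silyl adduct.

Step 3
Reactants: 5 methyl (3R)-3-hydroxy-5-phenylpent-4-ynoate
Product: 6 methyl (3R)-3-[(tert-butyldimethylsilyl)oxy]-5-phenylpent-4-ynoate
Conditions: TBSCl, imidazole, DMF, rt
Reagents that add atoms: tert-butyldimethylsilyl chloride, CC(C)(C)[Si](C)(C)Cl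
Why: Standard silylation of a secondary propargylic alcohol, which masks the hydroxyl against the ketene and provides the bulky group that later differentiates the alkene faces.

Step 4
Reactants: 6 methyl (3R)-3-[(tert-butyldimethylsilyl)oxy]-5-phenylpent-4-ynoate
Product: 7 methyl (3R,4Z)-3-[(tert-butyldimethylsilyl)oxy]-5-phenylpent-4-enoate
Conditions: H2 (1 atm), Pd on CaCO3 poisoned with Pb(OAc)2, quinoline, EtOAc, rt
Reagents that add atoms: none
Why: Lindlar semihydrogenation adds hydrogen syn to the aryl alkyne and should stop at the Z-alkene, with quinoline suppressing over-reduction and isomerisation.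

Step 5
Reactants: 7 methyl (3R,4Z)-3-[(tert-butyldimethylsilyl)oxy]-5-phenylpent-4-enoate; 8 trichloroacetyl chloride
Product: 10 methyl (3R)-3-[(tert-butyldimethylsilyl)oxy]-3-[(1S,4R)-3,3-dichloro-2-oxo-4-phenylcyclobutyl]propanoate, via dichloroketene 9 (not isolated)
Conditions: Zn–Cu couple, POCl3, Et2O, rt, slow addition of 8; rapid filtration through a short silica pad
Reagents that add atoms: none
Why: Dichloroketene from zinc dechlorination adds to the Z-styrenyl alkene in a stereospecific [2+2] cycloaddition, the ketene carbonyl carbon bonding to the carbon remote from phenyl so that CCl2 lies next to CHPh and the cis C6/C7 relation is kept; with the allylic C–H eclipsing the alkene (A1,3 strain) the ketene should approach anti to the bulky silyloxy group, which fixes C6 and C7.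

Step 6
Reactants: 11 (2-bromoethyl)benzene
Product: 12 2-phenylethylmagnesium bromide (THF solution, titrated and used directly)
Conditions: Mg turnings, I2 (cat.), THF, rt → 40 °C
Reagents that add atoms: magnesium, [Mg]
Why: Oxidative insertion of magnesium into a primary alkyl bromide (Grignard formation).

Step 7
Reactants: 10 methyl (3R)-3-[(tert-butyldimethylsilyl)oxy]-3-[(1S,4R)-3,3-dichloro-2-oxo-4-phenylcyclobutyl]propanoate; 12 2-phenylethylmagnesium bromide
Product: 14 (1R,5R,6S,7R)-5-[(tert-butyldimethylsilyl)oxy]-8,8-dichloro-7-phenyl-1-(2-phenylethyl)-2-oxabicyclo[4.2.0]octan-3-one, via tertiary cerium alkoxide 13 (not isolated)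
Conditions: CeCl3 (dried, 1.5 equiv), 12 (1.3 equiv), THF, −78 °C; −78 → −30 °C; AcOH in THF, −78 °C (PPTS cat., CH2Cl2, rt, only if open hydroxy ester remains)
Reagents that add atoms: none
Why: Transmetalation of the Grignard reagent to CeCl3 gives a weakly basic, oxophilic organocerium reagent that adds 1,2 to the strained, chlorine-activated C1 carbonyl faster than it enolises C6–H, eliminates the β-silyloxy group or attacks the methyl ester, and the tertiary cerium alkoxide 13 then attacks the side-chain ester in an intramolecular transesterification that expels methoxide. The closest known reaction type is organocerium addition to enolisable cyclobutanones followed by lactonisation of a δ-hydroxy ester. The one ring formed, the six-membered lactone (O2, C3, C4, C5, C6, C1), closes by 6-exo-trig acyl substitution of the C1 oxygen on C3. The one new stereocentre, C1, is set by the substrate: the C6 side chain and the C7 phenyl, cis to each other from the cycloaddition, shield one face of the cyclobutanone, so the phenethyl group enters anti to both and O2 ends cis to the side chain, the only arrangement from which the cis-fused lactone can close. The step needs chemoselectivity for ketone over ester, secured by the higher electrophilicity of the α,α-dichlorocyclobutanone at −78 °C, and π-facial selectivity, secured by the two cis substituents; the two chlorines block enolisation towards C8, and acylation of the alkoxide on ring closure plus the cold acidic quench should forestall semibenzilic ring contraction.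

Step 8
Reactants: 14 (1R,5R,6S,7R)-5-[(tert-butyldimethylsilyl)oxy]-8,8-dichloro-7-phenyl-1-(2-phenylethyl)-2-oxabicyclo[4.2.0]octan-3-one
Product: 15 (1R,5R,6S,7R)-8,8-dichloro-5-hydroxy-7-phenyl-1-(2-phenylethyl)-2-oxabicyclo[4.2.0]octan-3-one
Conditions: HF·pyridine, pyridine, THF, 0 °C → rt
Reagents that add atoms: none
Why: Fluoride cleavage of the silyl ether under buffered acidic conditions, which avoid base-induced β-elimination of the β-oxygenated lactone and leave the C–Cl bonds untouched.

Step 9
Reactants: 15 (1R,5R,6S,7R)-8,8-dichloro-5-hydroxy-7-phenyl-1-(2-phenylethyl)-2-oxabicyclo[4.2.0]octan-3-one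
Product: 16 (1R,6R,7R)-8,8-dichloro-7-phenyl-1-(2-phenylethyl)-2-oxabicyclo[4.2.0]octane-3,5-dione
Conditions: Dess–Martin periodinane (1.2 equiv), CH2Cl2, 0 °C → rt
Reagents that add atoms: none
Why: Dess–Martin oxidation of the secondary β-hydroxy lactone to the β-keto lactone under neutral conditions removes the auxiliary C5 stereocentre, and the cis ring fusion at C6 is the stable one, so enolisation should do no harm.

Step 10
Reactants: 16 (1R,6R,7R)-8,8-dichloro-7-phenyl-1-(2-phenylethyl)-2-oxabicyclo[4.2.0]octane-3,5-dione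
Product: 17 (1R,6S,7R)-8,8-dichloro-5-methoxy-7-phenyl-1-(2-phenylethyl)-2-oxabicyclo[4.2.0]oct-4-en-3-one
Conditions: Me2SO4, K2CO3, acetone, rt
Reagents that add atoms: dimethyl sulfate, COS(=O)(=O)OC
Why: O-Methylation of the cyclic β-keto lactone enolate at the ketone oxygen with dimethyl sulfate and K2CO3 is the standard entry to 4-methoxy-5,6-dihydro-2-pyranones, and the doubly stabilised C4 enolate forms without touching C6.

Step 11
Reactants: 17 (1R,6S,7R)-8,8-dichloro-5-methoxy-7-phenyl-1-(2-phenylethyl)-2-oxabicyclo[4.2.0]oct-4-en-3-one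
Product: 18 (1R,6S,7R,8RS)-8-chloro-5-methoxy-7-phenyl-1-(2-phenylethyl)-2-oxabicyclo[4.2.0]oct-4-en-3-one (C8 epimers, used together)
Conditions: Bu3SnH (1.1 equiv), AIBN (cat.), toluene, 80 °C
Reagents that add atoms: none
Why: Radical-chain hydrodechlorination should stop at the monochloride because chlorine abstraction from a gem-dichloride is much faster than from the secondary chloride formed, and the C8 configuration is immaterial since it is lost at the radical stage of step 14.

Step 12
Reactants: 19 malonyl dichloride (2 equiv)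
Product: 22 6-chloro-4-hydroxy-2H-pyran-2-one, via 6-chloro-4-hydroxy-2-oxo-2H-pyran-3-carbonyl chloride 20 (not isolated), via 6-chloro-4-hydroxy-2-oxo-2H-pyran-3-carboxylic acid 21 (not isolated)
Conditions: neat, rt, 5 d (HCl evolution); then H2O, THF, 0 → 40 °C
Reagents that add atoms: none
Why: Self-condensation of malonyl dichloride (C-acylation, then enol lactonisation with loss of HCl) gives the chloropyranone acid chloride, whose hydrolysis and decarboxylation of the vinylogous β-keto acid should leave the 6-chloro-4-hydroxy-2-pyranone.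

Step 13
Reactants: 22 6-chloro-4-hydroxy-2H-pyran-2-one
Product: 23 6-chloro-4-methoxy-2H-pyran-2-one
Conditions: Me2SO4, K2CO3, acetone, rt
Reagents that add atoms: dimethyl sulfate, COS(=O)(=O)OC
Why: O-Methylation of the acidic 4-hydroxy-2-pyranone with dimethyl sulfate and K2CO3 gives the 4-methoxy-2-pyranone, as for 4-hydroxy-6-methyl-2-pyranone, and anhydrous conditions spare the C6 chloride.

Step 14
Reactants: 18 (1R,6S,7R,8RS)-8-chloro-5-methoxy-7-phenyl-1-(2-phenylethyl)-2-oxabicyclo[4.2.0]oct-4-en-3-one; 23 6-chloro-4-methoxy-2H-pyran-2-one (2 equiv)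
Product: 24 (1R,6S,7S,8S)-5-methoxy-8-(4-methoxy-2-oxo-2H-pyran-6-yl)-7-phenyl-1-(2-phenylethyl)-2-oxabicyclo[4.2.0]oct-4-en-3-one (the target)
Conditions: NiBr2(dme) (10 mol %), 4,4'-di-tert-butyl-2,2'-bipyridine, [Ir(dF(CF3)ppy)2(dtbbpy)]PF6 (1 mol %), (Me3Si)3SiNH(1-adamantyl) (1.5 equiv), 2-tert-butyl-1,1,3,3-tetramethylguanidine, DMA/t-AmOH, blue LEDs, rt
Reagents that add atoms: none
Why: Nickel/photoredox cross-electrophile coupling in which an aminosilane-derived silyl radical abstracts chlorine from the unactivated secondary C8 chloride and the cyclobutyl radical is captured by the pyranonyl nickel species formed by oxidative addition of zerovalent nickel into the activated C6'–Cl bond, reductive elimination then forming C8–C6'; the nickel centre should approach the planar C8 radical on the exo face, anti to the C7 phenyl and to the lactone ring folded under the cyclobutane, which places the pyranone cis to the phenethyl group as in the target.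

**Compound list**

1 | methyl acetate | COC(C)=O | starting material
2 | 1-methoxy-1-(trimethylsilyloxy)ethene | COC(=C)O[Si](C)(C)C | intermediate
3 | 3-phenylprop-2-ynal | O=CC#Cc1ccccc1 | starting material
4 | methyl (3R)-5-phenyl-3-(trimethylsilyloxy)pent-4-ynoate | COC(=O)C[C@@H](O[Si](C)(C)C)C#Cc1ccccc1 | intermediate (not isolated)
5 | methyl (3R)-3-hydroxy-5-phenylpent-4-ynoate | COC(=O)C[C@@H](O)C#Cc1ccccc1 | intermediate
6 | methyl (3R)-3-[(tert-butyldimethylsilyl)oxy]-5-phenylpent-4-ynoate | COC(=O)C[C@@H](O[Si](C)(C)C(C)(C)C)C#Cc1ccccc1 | intermediate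
7 | methyl (3R,4Z)-3-[(tert-butyldimethylsilyl)oxy]-5-phenylpent-4-enoate | COC(=O)C[C@@H](O[Si](C)(C)C(C)(C)C)/C=C\c1ccccc1 | intermediate
8 | trichloroacetyl chloride | O=C(Cl)C(Cl)(Cl)Cl | starting material
9 | dichloroketene | O=C=C(Cl)Cl | intermediate (not isolated)
10 | methyl (3R)-3-[(tert-butyldimethylsilyl)oxy]-3-[(1S,4R)-3,3-dichloro-2-oxo-4-phenylcyclobutyl]propanoate | COC(=O)C[C@@H](O[Si](C)(C)C(C)(C)C)[C@H]1C(=O)C(Cl)(Cl)[C@H]1c1ccccc1 | intermediate
11 | (2-bromoethyl)benzene | BrCCc1ccccc1 | starting material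
12 | 2-phenylethylmagnesium bromide | Br[Mg]CCc1ccccc1 | intermediate
13 | dichlorocerium alkoxide of methyl (3R)-3-[(tert-butyldimethylsilyl)oxy]-3-[(1S,2R,4R)-3,3-dichloro-2-hydroxy-4-phenyl-2-(2-phenylethyl)cyclobutyl]propanoate | COC(=O)C[C@@H](O[Si](C)(C)C(C)(C)C)[C@H]1[C@](O[Ce](Cl)Cl)(CCc2ccccc2)C(Cl)(Cl)[C@H]1c1ccccc1 | intermediate (not isolated)
14 | (1R,5R,6S,7R)-5-[(tert-butyldimethylsilyl)oxy]-8,8-dichloro-7-phenyl-1-(2-phenylethyl)-2-oxabicyclo[4.2.0]octan-3-one | CC(C)(C)[Si](C)(C)O[C@@H]1CC(=O)O[C@]2(CCc3ccccc3)[C@H]1[C@H](c1ccccc1)C2(Cl)Cl | intermediate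
15 | (1R,5R,6S,7R)-8,8-dichloro-5-hydroxy-7-phenyl-1-(2-phenylethyl)-2-oxabicyclo[4.2.0]octan-3-one | O[C@@H]1CC(=O)O[C@]2(CCc3ccccc3)[C@H]1[C@H](c1ccccc1)C2(Cl)Cl | intermediate
16 | (1R,6R,7R)-8,8-dichloro-7-phenyl-1-(2-phenylethyl)-2-oxabicyclo[4.2.0]octane-3,5-dione | O=C1CC(=O)O[C@]2(CCc3ccccc3)[C@H]1[C@H](c1ccccc1)C2(Cl)Cl | intermediate
17 | (1R,6S,7R)-8,8-dichloro-5-methoxy-7-phenyl-1-(2-phenylethyl)-2-oxabicyclo[4.2.0]oct-4-en-3-one | COC1=CC(=O)O[C@]2(CCc3ccccc3)[C@H]1[C@H](c1ccccc1)C2(Cl)Cl | intermediate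
18 | (1R,6S,7R,8RS)-8-chloro-5-methoxy-7-phenyl-1-(2-phenylethyl)-2-oxabicyclo[4.2.0]oct-4-en-3-one | COC1=CC(=O)O[C@]2(CCc3ccccc3)[C@H]1[C@H](c1ccccc1)C2Cl | intermediate
19 | malonyl dichloride | O=C(Cl)CC(=O)Cl | starting material
20 | 6-chloro-4-hydroxy-2-oxo-2H-pyran-3-carbonyl chloride | O=C(Cl)C1=C(O)C=C(Cl)OC1=O | intermediate (not isolated)
21 | 6-chloro-4-hydroxy-2-oxo-2H-pyran-3-carboxylic acid | OC(=O)C1=C(O)C=C(Cl)OC1=O | intermediate (not isolated)
22 | 6-chloro-4-hydroxy-2H-pyran-2-one | OC1=CC(=O)OC(Cl)=C1 | intermediate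
23 | 6-chloro-4-methoxy-2H-pyran-2-one | COC1=CC(=O)OC(Cl)=C1 | intermediate
24 | (1R,6S,7S,8S)-5-methoxy-8-(4-methoxy-2-oxo-2H-pyran-6-yl)-7-phenyl-1-(2-phenylethyl)-2-oxabicyclo[4.2.0]oct-4-en-3-one | COC1=CC(=O)O[C@]2(CCc3ccccc3)[C@H]1[C@H](c1ccccc1)[C@H]2c1cc(OC)cc(=O)o1 | target

**Step count and risks**

Total step count: 14. Longest linear sequence: 11 steps (steps 1, 2, 3, 4, 5, 7, 8, 9, 10, 11, 14); steps 6, 12 and 13 are convergent branches.

Step 14. What may go wrong: slow chlorine-atom abstraction from the hindered secondary C8 chloride, so that the silyl radical is used up unproductively; consumption of the chloropyranone by the base; or capture of the radical on the endo face. The fallback sets out from 7 and comes back at 24. It changes the C8 handle to bromine so that the last bond can be made by a thermal, base-free reductive coupling. Zinc dehalogenation of tribromoacetyl chloride gives dibromoketene F1, whose [2+2] addition to 7 should give the dibromocyclobutanone F2. Organocerium addition of 12 passes through the cerium alkoxide F3 and closes to the dibromo lactone F4. HF·pyridine then gives the alcohol F5, Dess–Martin oxidation the keto lactone F6, dimethyl sulfate with K2CO3 the enol ether F7, and one equivalent of Bu3SnH the monobromide F8. F8 and 23 are joined with NiBr2(dme), 4,4'-di-tert-butyl-2,2'-bipyridine, zinc dust and NaI in DMA at 40 °C, the standard reductive coupling of secondary alkyl bromides with sp2 halides, to give 24.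

Step 7. What may go wrong: β-hydride transfer from the phenethyl reagent (reduction of the ketone), halogen–metal exchange, or ring contraction of the α,α-dichloro alkoxide before it lactonises. The fallback sets out from 10 and comes back at 14. The sp3 nucleophile is replaced by a smaller sp nucleophile without β-hydrogens: lithium phenylacetylide with CeCl3 in THF at −78 °C should add to the same open face to give the cerium alkoxide F9, which lactonises to the alkynyl lactone F10. Hydrogenation of the triple bond over PtO2 in ethyl acetate, which spares the C–Cl bonds, then gives 14.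

Step 5. What may go wrong: approach of the ketene syn to the silyloxy group (reversed π-facial sense), which would lead into the enantiomeric ring series. The fallback sets out from 3 (with 2) and comes back at 16. Because C5 is destroyed in step 9, a reversed sense is answered by entering the antipodal C5 series. The enantiomeric ligand in the aldol gives the silyl adduct F11 and, after acid, the (3S)-hydroxy ester F12. Silylation gives the silyl ether F13 and Lindlar reduction the Z-alkene F14. Syn-selective cycloaddition of 9 then gives the cyclobutanone F15, which has the ring configuration of 10 and the opposite C5 configuration. The organocerium step passes through the cerium alkoxide F16 to the lactone F17, desilylation gives the alcohol F18, and Dess–Martin oxidation converges on 16.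

**Further compounds**

F1 | step 14 | dibromoketene | O=C=C(Br)Br
F2 | step 14 | methyl (3R)-3-[(tert-butyldimethylsilyl)oxy]-3-[(1S,4R)-3,3-dibromo-2-oxo-4-phenylcyclobutyl]propanoate | COC(=O)C[C@@H](O[Si](C)(C)C(C)(C)C)[C@H]1C(=O)C(Br)(Br)[C@H]1c1ccccc1
F3 | step 14 | dichlorocerium alkoxide of methyl (3R)-3-[(tert-butyldimethylsilyl)oxy]-3-[(1S,2R,4R)-3,3-dibromo-2-hydroxy-4-phenyl-2-(2-phenylethyl)cyclobutyl]propanoate | COC(=O)C[C@@H](O[Si](C)(C)C(C)(C)C)[C@H]1[C@](O[Ce](Cl)Cl)(CCc2ccccc2)C(Br)(Br)[C@H]1c1ccccc1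
F4 | step 14 | (1R,5R,6S,7R)-8,8-dibromo-5-[(tert-butyldimethylsilyl)oxy]-7-phenyl-1-(2-phenylethyl)-2-oxabicyclo[4.2.0]octan-3-one | CC(C)(C)[Si](C)(C)O[C@@H]1CC(=O)O[C@]2(CCc3ccccc3)[C@H]1[C@H](c1ccccc1)C2(Br)Br
F5 | step 14 | (1R,5R,6S,7R)-8,8-dibromo-5-hydroxy-7-phenyl-1-(2-phenylethyl)-2-oxabicyclo[4.2.0]octan-3-one | O[C@@H]1CC(=O)O[C@]2(CCc3ccccc3)[C@H]1[C@H](c1ccccc1)C2(Br)Br
F6 | step 14 | (1R,6R,7R)-8,8-dibromo-7-phenyl-1-(2-phenylethyl)-2-oxabicyclo[4.2.0]octane-3,5-dione | O=C1CC(=O)O[C@]2(CCc3ccccc3)[C@H]1[C@H](c1ccccc1)C2(Br)Br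
F7 | step 14 | (1R,6S,7R)-8,8-dibromo-5-methoxy-7-phenyl-1-(2-phenylethyl)-2-oxabicyclo[4.2.0]oct-4-en-3-one | COC1=CC(=O)O[C@]2(CCc3ccccc3)[C@H]1[C@H](c1ccccc1)C2(Br)Br
F8 | step 14 | (1R,6S,7R,8RS)-8-bromo-5-methoxy-7-phenyl-1-(2-phenylethyl)-2-oxabicyclo[4.2.0]oct-4-en-3-one | COC1=CC(=O)O[C@]2(CCc3ccccc3)[C@H]1[C@H](c1ccccc1)C2Br
F9 | step 7 | dichlorocerium alkoxide of methyl (3R)-3-[(tert-butyldimethylsilyl)oxy]-3-[(1S,2S,4R)-3,3-dichloro-2-hydroxy-4-phenyl-2-(phenylethynyl)cyclobutyl]propanoate | COC(=O)C[C@@H](O[Si](C)(C)C(C)(C)C)[C@H]1[C@](O[Ce](Cl)Cl)(C#Cc2ccccc2)C(Cl)(Cl)[C@H]1c1ccccc1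
F10 | step 7 | (1S,5R,6S,7R)-5-[(tert-butyldimethylsilyl)oxy]-8,8-dichloro-7-phenyl-1-(phenylethynyl)-2-oxabicyclo[4.2.0]octan-3-one | CC(C)(C)[Si](C)(C)O[C@@H]1CC(=O)O[C@]2(C#Cc3ccccc3)[C@H]1[C@H](c1ccccc1)C2(Cl)Cl
F11 | step 5 | methyl (3S)-5-phenyl-3-(trimethylsilyloxy)pent-4-ynoate | COC(=O)C[C@H](O[Si](C)(C)C)C#Cc1ccccc1
F12 | step 5 | methyl (3S)-3-hydroxy-5-phenylpent-4-ynoate | COC(=O)C[C@H](O)C#Cc1ccccc1
F13 | step 5 | methyl (3S)-3-[(tert-butyldimethylsilyl)oxy]-5-phenylpent-4-ynoate | COC(=O)C[C@H](O[Si](C)(C)C(C)(C)C)C#Cc1ccccc1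
F14 | step 5 | methyl (3S,4Z)-3-[(tert-butyldimethylsilyl)oxy]-5-phenylpent-4-enoate | COC(=O)C[C@H](O[Si](C)(C)C(C)(C)C)/C=C\c1ccccc1
F15 | step 5 | methyl (3S)-3-[(tert-butyldimethylsilyl)oxy]-3-[(1S,4R)-3,3-dichloro-2-oxo-4-phenylcyclobutyl]propanoate | COC(=O)C[C@H](O[Si](C)(C)C(C)(C)C)[C@H]1C(=O)C(Cl)(Cl)[C@H]1c1ccccc1
F16 | step 5 | dichlorocerium alkoxide of methyl (3S)-3-[(tert-butyldimethylsilyl)oxy]-3-[(1S,2R,4R)-3,3-dichloro-2-hydroxy-4-phenyl-2-(2-phenylethyl)cyclobutyl]propanoate | COC(=O)C[C@H](O[Si](C)(C)C(C)(C)C)[C@H]1[C@](O[Ce](Cl)Cl)(CCc2ccccc2)C(Cl)(Cl)[C@H]1c1ccccc1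
F17 | step 5 | (1R,5S,6S,7R)-5-[(tert-butyldimethylsilyl)oxy]-8,8-dichloro-7-phenyl-1-(2-phenylethyl)-2-oxabicyclo[4.2.0]octan-3-one | CC(C)(C)[Si](C)(C)O[C@H]1CC(=O)O[C@]2(CCc3ccccc3)[C@H]1[C@H](c1ccccc1)C2(Cl)Cl
F18 | step 5 | (1R,5S,6S,7R)-8,8-dichloro-5-hydroxy-7-phenyl-1-(2-phenylethyl)-2-oxabicyclo[4.2.0]octan-3-one | O[C@H]1CC(=O)O[C@]2(CCc3ccccc3)[C@H]1[C@H](c1ccccc1)C2(Cl)Cl
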